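## The problem

The target 28 is a labdane: a trans-fused decalin (ring A: C1–C5 and C10; ring B: C5–C10) whose C9 carries a two-carbon tether (C11–C12) to a β-substituted butenolide (C13–C16, carbonyl at C15). It has three stereocentres: the ring-fusion pair C5 (S, α-H) and quaternary C10 (S, β-methyl), and C6 (R), whose acetoxy group is axial on the β-face, syn to the C10 methyl and the 4β-methyl groups. C5 is the natural anchor, because C10 can be set by alkylation anti to the C5 substituent once C5 is fixed. The rigid trans-decalin then exposes only its α-face, so the 6β-oxygen is best made by hydride delivery to a C6 ketone and not by bringing oxygen in from the shielded β-face. The C8=C9 alkene is tetrasubstituted and lies next to the quaternary C10, so it must be made regiospecifically, with no elimination or isomerisation that could move it to C7=C8 or C9=C11. The butenolide will not survive strong base, hydride or organometallic reagents, the axial homoallylic acetate is open to hydrolysis and elimination, and the electron-rich alkene is open to acid and electrophilic oxidants; these groups must appear late or stay masked. The enabling feature is the array C4–C5–C10–C9–C8(CH3): the gem-dimethyl carbon C4 on the ring-fusion CH, the methyl-bearing C10 and the C8-methyl/C9 pair are the isopropenyl carbon, the stereocentre, the α'-carbon and the methyl enone of (R)-carvone 1. Ring B and the absolute configuration can therefore be bought, and ring A closed by joining C4 to C3 of a three-carbon acryloyl unit (C1–C3).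

## Retrosynthesis

**Acetate and butenolide (28 ⇒ 27 ⇒ 26 ⇒ 24 ⇒ 22).** No skeletal bond is cut. The acetate is put on last, on the free 6β-alcohol 27 released from silyl ether 26. The butenolide is traced through hydroxybutenolide 24 to the 3-substituted furan 22, because a furan tolerates the hydride, base and palladium chemistry that a butenolide would not. The forward steps must place the carbonyl at C15 (not C16) and spare the C8=C9 alkene.

**C9–C11 (22 ⇒ 18 + 20).** Cutting the sp2–sp3 bond C9–C11 gives enol triflate 18 and 3-vinylfuran 20 (from aldehyde 19), joined through alkylborane 21. The neighbouring cuts at C11–C12 or C12–C13 would need an allylic C11 electrophile prone to transposition. Adding a side-chain organometallic to a C9 ketone and dehydrating would leave the alkene position open. The coupling fixes the double bond where the triflate was, and removes six carbons and the heteroaromatic ring from the precursor. It asks for a cross-coupling at a tetrasubstituted triflate beside a quaternary carbon.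

**Enol triflate (18 ⇒ 16).** Triflate 18 is the trapped enolate 17 of a conjugate reduction of enone 16. This disconnection lets the α-methyl enone inherited from carvone supply the C8 methyl group and the C8=C9 alkene regiospecifically, since C9 has only one enolisable neighbour. The forward step needs 1,4- over 1,2-hydride addition, which the quaternary C10 favours.

**C6 oxygen (16 ⇒ 15 ⇒ 14 ⇒ 12).** The C6–O bond is cut at the ketone level: silyl ether 16 comes from alcohol 15, which comes from ene-dione 14, made by γ-oxidation of enone 12. A direct γ-hydroxylation through a dienol derivative would bring oxygen in from the open α-face and give the wrong epimer. Hydride delivered from that same face to the C6 ketone gives the required 6β-alcohol. The forward reduction must choose C6 over C9, which the shielding of C9 should ensure.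

**C1 oxygen (12 ⇒ 11 ⇒ 10 ⇒ 9).** The C1 carbonyl activates the acceptor in the ring closure and has no place in the target. It is removed right after the cyclisation, by chemoselective reduction of dione 9 to alcohol 10 and radical deoxygenation of thiocarbonyl derivative 11. Doing this before the C6 chemistry keeps the later ene-dione reduction a two-carbonyl and not a three-carbonyl problem.

**Ring A, C3–C4 (9 ⇒ 8).** Cutting C3–C4 opens ring A to the monocyclic 6-acryloyl-6-methylcarvone 8. A cut at C1–C10 (intramolecular acylation) would not control the ring fusion, and C4–C5 offers no handle. C3–C4 joins a tertiary radical to an enone terminus, the most reliable way to make a bond to a fully substituted carbon. The forward reaction must turn the isopropenyl group into a C4 radical in the presence of two enones and close 6-endo. The trans fusion is already fixed by the substituents on C5 and C10.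

**C10 substituents (8 ⇒ 7 ⇒ 4 + 5; 4 ⇒ 1 + 2).** The acryloyl group is cut at C1–C10 to the aldol adduct 7 of 6-methylcarvone 4 and acrolein 5 (via enolate 6). The C10 methyl group is cut to (R)-carvone 1 and iodomethane 2 (via enolate 3). The order matters: the second electrophile enters anti to the isopropenyl group, so methyl first and acrolein second places the three-carbon arm trans to the isopropenyl group, as the trans-decalin requires.

## Roads not taken

**Alternative 1:** Both substituents of the C8=C9 alkene would be installed at once on a strained cyclohexyne. Fluoride would unmask the C8≡C9 alkyne from the vicinal silyl triflate A1, a methylcopper reagent would add methyl to C8, and the resulting C9 alkenylcopper would be alkylated by 3-(2-iodoethyl)furan A2 to give the furan labdane A3. Its merit is real: A3 is two operations from the target, and the tetrasubstituted alkene, the C8 methyl group and the whole side chain arrive in one flask, where the adopted plan needs steps 11 and 13. The weak points are these: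
- A1 already contains the complete trans-decalin with the 6β-oxygen and a silyl/triflate pair beside the quaternary C10, so ring construction and all three stereocentres are only postponed.
- Which alkyne carbon receives methyl depends on a small distortion of the cyclohexyne by C10.
- A hindered tetrasubstituted alkenylcopper reacts sluggishly with an unactivated primary iodide such as A2, so protonation would compete.
- Three-component trapping of a ring-fused cyclohexyne by a cuprate and an alkyl halide is not established on this substrate class.

Against its shorter endgame, the adopted plan sets complete stereocontrol from 1 and well-precedented bond formations throughout.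

**Alternative 2:** Ring B would be built by a Diels–Alder reaction between silyl dienol ether A4 (C10=C5–C6=C7) and the alkynoyl pyrazole A5, forming C7–C8 and C9–C10 and giving adduct A6. This road is better than the adopted plan at C6: the oxygen is present from the start as a silyl enol ether, and hydrolysis and α-face hydride reduction would give the 6β-alcohol without steps 8 to 10. It is also convergent and uses cheap achiral partners. The weak points are these:
- The diene terminus C10 is fully substituted and the diene is twisted out of planarity by the flanking methyl groups.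
- The dienophile is an internal alkyne.
- The only stereocentre formed, quaternary C10, would depend on an untested chiral Lewis acid that must differentiate the faces of a very hindered diene.
- C5 would be set afterwards by protonation.
- The C11 acyl group would need reduction and a four-carbon extension through an allylic system prone to SN2' reaction.

The adopted plan spends three steps on C6 but takes C5 and C10 from the chiral pool with predictable relative configuration.

**Alternative 3:** Ring A would be closed by an asymmetric allylic dearomatisation of the phenol carbonate A7. A zerovalent palladium catalyst with a chiral diphosphine would ionise the carbonate, and the ortho carbon C10 of the phenolate would attack the allyl terminus C1, giving dienone A8. It is attractive as catalytic asymmetric synthesis from a flat arene: C10 and ring A arise in one step, and the C6 and C9 oxygens and the C8 methyl group come with the aromatic ring. In oxygenation pattern it is ahead of the adopted plan. The weak points are these: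
- Closure through C1 puts C2=C3 inside the six-membered ring, which requires the anti allyl complex, whereas the bulky quaternary C4 substituent strongly favours the syn complex.
- The attacked carbon C10 carries a methyl group and sits between the phenolate carbon and the tertiary-alkyl-substituted C5.
- A8 is a cross-conjugation-free 2,4-cyclohexadienone prone to dimerisation.
- A8 still needs hydrogenation of C2=C3, reduction at C5 with control of the ring fusion, and several redox adjustments.

The adopted plan sets against the elegance of this step a ring closure that cannot give the wrong ring fusion and an absolute configuration that does not depend on catalyst performance.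

Key step: step 4

Remark on the chemistry: labdane numbering is used for all bicyclic compounds (C17 = methyl on C8, C20 = methyl on C10). Alcohol 10 and peroxide 13 are drawn as the expected major epimers; their C1 and C6 configurations are erased in steps 7 and 8. Commercial solutions of LiN(i-Pr)2, LiBH(s-Bu)3 and 9-BBN-H are assumed.

## Route

Step 1
Reactants: 1 (R)-(−)-carvone; 2 iodomethane
Product: 4 trans-6-methylcarvone (minor cis epimer carried along), via carvone lithium enolate 3 (not isolated)
Conditions: LiN(i-Pr)2, THF, −78 °C; then MeI, −78 to 0 °C
Reagents that add atoms: LiN(i-Pr)2, [Li]N(C(C)C)C(C)C (lithium, carried only in intermediate 3)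
Why: Kinetic deprotonation at the α'-carbon (the future C10) and SN2 methylation of the cross-conjugated enolate (enolate alkylation); the configuration of the new methine does not matter because it is planarised again in step 2.

Step 2
Reactants: 4 trans-6-methylcarvone; 5 acrolein
Product: 7 6-(1-hydroxyprop-2-enyl)-6-methylcarvone (hydroxyallyl group trans to isopropenyl; both carbinol epimers), via 6-methylcarvone lithium enolate 6 (not isolated)
Conditions: LiN(i-Pr)2, THF, −78 °C; acrolein, −78 °C; AcOH quench at −78 °C
Reagents that add atoms: LiN(i-Pr)2, [Li]N(C(C)C)C(C)C (lithium, carried only in intermediate 6)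
Why: Aldol addition of the tetrasubstituted lithium enolate to the aldehyde carbon of acrolein, on the face anti to the neighbouring isopropenyl group, sets quaternary C10 with its methyl group cis to isopropenyl; the cold acidic quench forestalls retro-aldol cleavage, and the carbinol epimers converge in step 3.

Step 3
Reactants: 7 6-(1-hydroxyprop-2-enyl)-6-methylcarvone
Product: 8 6-acryloyl-6-methylcarvone (acryloyl trans to isopropenyl)
Conditions: Dess–Martin periodinane, CH2Cl2, 0 °C to rt
Reagents that add atoms: none
Why: Dess–Martin oxidation of the secondary allylic alcohol under neutral, non-enolising conditions gives the vinyl ketone without touching the alkenes; quaternary C10 cannot epimerise.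

Step 4
Reactants: 8 6-acryloyl-6-methylcarvone
Product: 9 4,4,8,10-tetramethyl-trans-decal-7-ene-1,9-dione (5α-H and 10β-methyl)
Conditions: Fe(acac)3 (substoichiometric), PhSiH3, EtOH/ethylene glycol, 60 °C
Reagents that add atoms: none
Why: An iron hydride formed from Fe(acac)3 (trivalent iron), PhSiH3 and ethanol transfers a hydrogen atom to the terminal CH2 of the electron-rich 1,1-disubstituted isopropenyl alkene and gives the tertiary C4 radical. This nucleophilic radical adds to the β-carbon C3 of the acryloyl group in a 6-endo-trig closure of ring A (C3–C4 bond); the resulting C2 α-keto radical is reduced by divalent iron to the enolate and protonated by the solvent, which returns trivalent iron. The closest known reaction type is the iron-hydride reductive olefin coupling in its intramolecular Giese-type form, which is established for quaternary carbons and decalins from isopropenyl donors and enone acceptors. No stereocentre is created, since C2 and C3 become methylenes and C4 carries two methyl groups. The trans ring fusion follows from the trans relationship of the two arms set at C5 (from carvone) and C10 (step 2), which are held diequatorial so that only the trans-decalin can close. The step needs hydrogen-atom transfer to the isopropenyl group in preference to the two enone alkenes, which the higher reactivity of electron-rich alkenes toward the metal hydride secures. It also needs 6-endo over 5-exo attack, which polarity matching secures, because a 5-exo closure would join the nucleophilic radical to the α-carbon C2 and leave a primary radical. The ring enone cannot be reached by the C4 radical and is kept for steps 8 to 11.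

Step 5
Reactants: 9 4,4,8,10-tetramethyl-trans-decal-7-ene-1,9-dione
Product: 10 1β-hydroxy-4,4,8,10-tetramethyl-trans-decal-7-en-9-one
Conditions: NaBH4 (limited amount), MeOH/CH2Cl2, −40 °C
Reagents that add atoms: none
Why: Chemoselective borohydride reduction: the saturated C1 ketone is more electrophilic than the conjugated C9 ketone, which is also flanked by C10 and the methyl-bearing C8; axial attack anti to the C10 methyl group should give mainly the equatorial 1β-alcohol, whose configuration is of no consequence.

Step 6
Reactants: 10 1β-hydroxy-4,4,8,10-tetramethyl-trans-decal-7-en-9-one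
Product: 11 O-(imidazol-1-ylthiocarbonyl) derivative of 10
Conditions: 1,1'-thiocarbonyldiimidazole, DMAP (cat.), ClCH2CH2Cl, 70 °C
Reagents that add atoms: 1,1'-thiocarbonyldiimidazole, S=C(n1ccnc1)n1ccnc1
Why: Thioacylation of the hindered secondary alcohol under nearly neutral conditions gives the Barton–McCombie substrate and avoids the free alkoxide that could trigger retro-aldol cleavage of the β-hydroxy ketone.

Step 7
Reactants: 11 O-(imidazol-1-ylthiocarbonyl) derivative of 10
Product: 12 4,4,8,10-tetramethyl-trans-decal-7-en-9-one
Conditions: Bu3SnH (high concentration), AIBN (cat.), toluene, 100 °C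
Reagents that add atoms: none
Why: Barton–McCombie deoxygenation: the stannyl radical adds to the thiocarbonyl group, the C1–O bond fragments and the secondary C1 radical takes hydrogen from Bu3SnH; the high stannane concentration keeps hydrogen transfer ahead of a possible 1,2-acyl shift of the β-keto radical.

Step 8
Reactants: 12 4,4,8,10-tetramethyl-trans-decal-7-en-9-one
Product: 14 4,4,8,10-tetramethyl-trans-decal-7-ene-6,9-dione, via C6 tert-butyl peroxide 13 (not isolated)
Conditions: Pd(OH)2/C (cat.), t-BuOOH, K2CO3 (substoichiometric), CH2Cl2, 4 °C
Reagents that add atoms: tert-butyl hydroperoxide, CC(C)(C)OO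
Why: Palladium-catalysed tert-butyl hydroperoxide oxidation of an enone at its γ-methylene: peroxy radicals abstract a C6 hydrogen (the only allylic methylene, C10 being quaternary), the stabilised radical is trapped as peroxide 13, and base-induced Kornblum–DeLaMare fragmentation gives the ketone. The C6 configuration of 13 is lost.

Step 9
Reactants: 14 4,4,8,10-tetramethyl-trans-decal-7-ene-6,9-dione
Product: 15 6β-hydroxy-4,4,8,10-tetramethyl-trans-decal-7-en-9-one
Conditions: NaBH4, CeCl3·7H2O, MeOH, −78 °C
Reagents that add atoms: none
Why: Luche 1,2-reduction: C6 is far more accessible than C9, which lies between quaternary C10 and the methyl-bearing C8. Hydride attacks C6 from the open α-face, opposite the syn-axial 10β- and 4β-methyl groups, and sets the axial 6β-alcohol.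

Step 10
Reactants: 15 6β-hydroxy-4,4,8,10-tetramethyl-trans-decal-7-en-9-one
Product: 16 6β-(triethylsilyloxy)-4,4,8,10-tetramethyl-trans-decal-7-en-9-one
Conditions: Et3SiOTf, 2,6-lutidine, CH2Cl2, −78 to 0 °C
Reagents that add atoms: triethylsilyl triflate, CC[Si](CC)(CC)OS(=O)(=O)C(F)(F)F
Why: Silylation with the reactive silyl triflate protects the hindered axial alcohol against the hydride and base of steps 11 to 15; a triethylsilyl group is small enough to go on and come off at this position.

Step 11
Reactants: 16 6β-(triethylsilyloxy)-4,4,8,10-tetramethyl-trans-decal-7-en-9-one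
Product: 18 6β-(triethylsilyloxy)-4,4,8,10-tetramethyl-trans-decal-8-en-9-yl triflate, via C9 lithium enolate 17 (not isolated)
Conditions: LiBH(s-Bu)3, THF, −78 °C; then PhNTf2, −78 °C to rt
Reagents that add atoms: N-phenylbis(trifluoromethanesulfonimide), O=S(=O)(N(c1ccccc1)S(=O)(=O)C(F)(F)F)C(F)(F)F; LiBH(s-Bu)3, [Li+].CCC(C)[BH-](C(C)CC)C(C)CC (lithium, carried only in intermediate 17)
Why: Conjugate hydride addition of the bulky borohydride to the β-unsubstituted, α-methyl cyclohexenone at C7 gives the C8=C9 enolate regiospecifically, 1,2-attack at C9 being blocked by quaternary C10. O-triflation traps it as the tetrasubstituted enol triflate (conjugate reduction–enolate triflation, as practised on carvone itself).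

Step 12
Reactants: 19 furan-3-carbaldehyde
Product: 20 3-vinylfuran
Conditions: Ph3PCH3Br, KOt-Bu, THF, 0 °C to rt
Reagents that add atoms: methyltriphenylphosphonium bromide, C[P+](c1ccccc1)(c1ccccc1)c1ccccc1.[Br-]
Why: Wittig methylenation of the aldehyde with the non-stabilised ylide; the volatile vinylfuran is used as a solution.

Step 13
Reactants: 18 6β-(triethylsilyloxy)-4,4,8,10-tetramethyl-trans-decal-8-en-9-yl triflate; 20 3-vinylfuran
Product: 22 6β-(triethylsilyloxy)-15,16-epoxylabda-8,13(16),14-triene, via furylethyl-9-BBN 21 (not isolated)
Conditions: 20, 9-BBN-H, THF, 0 °C to rt; then 18, PdCl2(dppf) (cat.), AsPh3 (cat.), Cs2CO3, DMF/THF/H2O, rt to 50 °C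
Reagents that add atoms: 9-borabicyclo[3.3.1]nonane, B1C2CCCC1CCC2 (boron, carried only in intermediate 21)
Why: Anti-Markovnikov hydroboration of the vinyl group gives the primary alkylborane, which undergoes B-alkyl Suzuki–Miyaura coupling with the enol triflate (oxidative addition to zerovalent palladium, base-assisted transmetalation, reductive elimination) and forms C9–C11 with the alkene fixed at C8=C9. The bidentate ferrocenyl phosphine suppresses β-hydride elimination.

Step 14
Reactants: 22 6β-(triethylsilyloxy)-15,16-epoxylabda-8,13(16),14-triene
Product: 24 16-hydroxy-6β-(triethylsilyloxy)labda-8,13-dien-15,16-olide (both C16 epimers), via furan endoperoxide 23 (not isolated)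
Conditions: O2, hν (visible), tetraphenylporphyrin (cat.), i-Pr2NEt, CH2Cl2, −78 °C
Reagents that add atoms: dioxygen, O=O
Why: [4+2] addition of singlet oxygen to the furan gives the endoperoxide; the hindered amine removes the more accessible proton at C15, remote from the side chain, so that C15 becomes the lactone carbonyl and C16 the lactol carbon (regioselective furan photo-oxygenation). At −78 °C the furan should react faster than the shielded tetrasubstituted alkene.

Step 15
Reactants: 24 16-hydroxy-6β-(triethylsilyloxy)labda-8,13-dien-15,16-olide
Product: 26 6β-(triethylsilyloxy)labda-8,13-dien-15,16-olide, via sodium hydroxy enoate 25 (not isolated)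
Conditions: NaBH4, EtOH, 0 °C; then 1 M HCl, 0 °C to rt
Reagents that add atoms: NaBH4, [Na+].[BH4-] (sodium, carried only in intermediate 25)
Why: The γ-hydroxybutenolide reacts through its ring-opened formyl carboxylate: borohydride reduces the C16 aldehyde, the conjugated carboxylate is inert, and acidification closes the (Z)-hydroxy acid to the 15,16-olide. Partial loss of the silyl group here would be harmless in view of step 16.

Step 16
Reactants: 26 6β-(triethylsilyloxy)labda-8,13-dien-15,16-olide
Product: 27 6β-hydroxylabda-8,13-dien-15,16-olide
Conditions: HF·pyridine, THF/pyridine, 0 °C to rt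
Reagents that add atoms: none
Why: Fluoride-driven desilylation in a buffered, weakly acidic medium that the butenolide and the tetrasubstituted alkene tolerate; C6 is untouched.

Step 17
Reactants: 27 6β-hydroxylabda-8,13-dien-15,16-olide
Product: 28 6β-acetoxylabda-8,13-dien-15,16-olide (5S,6R,10S; CNP0128495.1)
Conditions: Ac2O, DMAP, pyridine, 40 °C
Reagents that add atoms: acetic anhydride, CC(=O)OC(C)=O
Why: Nucleophile-catalysed acetylation of the hindered axial 6β-alcohol with retention at C6; the weakly basic medium should not deconjugate the butenolide.

## Compound list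

1 | (R)-(−)-carvone | CC1=CC[C@H](CC1=O)C(C)=C | starting material
2 | iodomethane | CI | starting material
3 | lithium enolate of carvone (O–Li on C1, C1=C6, carvone numbering) | CC1=CC[C@H](C=C1O[Li])C(C)=C | intermediate
4 | trans-6-methylcarvone (methyl anti to isopropenyl; minor cis epimer carried along) | C[C@H]1[C@H](C(C)=C)CC=C(C)C1=O | intermediate
5 | acrolein | C=CC=O | starting material
6 | lithium enolate of 6-methylcarvone (tetrasubstituted C1=C6 enolate) | [Li]OC1=C(C)[C@H](C(C)=C)CC=C1C | intermediate
7 | 6-(1-hydroxyprop-2-enyl)-6-methylcarvone (hydroxyallyl trans to isopropenyl; both carbinol epimers) | C=CC(O)[C@@]1(C)[C@H](C(C)=C)CC=C(C)C1=O | intermediate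
8 | 6-acryloyl-6-methylcarvone (acryloyl trans, methyl cis to isopropenyl) | C=CC(=O)[C@@]1(C)[C@H](C(C)=C)CC=C(C)C1=O | intermediate
9 | 4,4,8,10-tetramethyl-trans-decal-7-ene-1,9-dione (5α-H, 10β-methyl) | C1C=C(C)C(=O)[C@@]2(C)C(=O)CCC(C)(C)[C@H]12 | intermediate
10 | 1β-hydroxy-4,4,8,10-tetramethyl-trans-decal-7-en-9-one | C1C=C(C)C(=O)[C@@]2(C)[C@H](O)CCC(C)(C)[C@H]12 | intermediate
11 | 1β-O-(imidazol-1-ylthiocarbonyl) derivative of 10 | C1C=C(C)C(=O)[C@@]2(C)[C@H](OC(=S)n3ccnc3)CCC(C)(C)[C@H]12 | intermediate
12 | 4,4,8,10-tetramethyl-trans-decal-7-en-9-one | C1C=C(C)C(=O)[C@@]2(C)CCCC(C)(C)[C@H]12 | intermediate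
13 | 6-(tert-butylperoxy)-4,4,8,10-tetramethyl-trans-decal-7-en-9-one (6α epimer drawn; either epimer converges) | CC(C)(C)OO[C@H]1C=C(C)C(=O)[C@@]2(C)CCCC(C)(C)[C@H]12 | intermediate
14 | 4,4,8,10-tetramethyl-trans-decal-7-ene-6,9-dione | O=C1C=C(C)C(=O)[C@@]2(C)CCCC(C)(C)[C@H]12 | intermediate
15 | 6β-hydroxy-4,4,8,10-tetramethyl-trans-decal-7-en-9-one | O[C@@H]1C=C(C)C(=O)[C@@]2(C)CCCC(C)(C)[C@H]12 | intermediate
16 | 6β-(triethylsilyloxy)-4,4,8,10-tetramethyl-trans-decal-7-en-9-one | CC[Si](CC)(CC)O[C@@H]1C=C(C)C(=O)[C@@]2(C)CCCC(C)(C)[C@H]12 | intermediate
17 | lithium C8=C9 enolate of the 7,8-dihydro derivative of 16 | CC[Si](CC)(CC)O[C@@H]1CC(C)=C(O[Li])[C@@]2(C)CCCC(C)(C)[C@H]12 | intermediate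
18 | 6β-(triethylsilyloxy)-4,4,8,10-tetramethyl-trans-decal-8-en-9-yl triflate | CC[Si](CC)(CC)O[C@@H]1CC(C)=C(OS(=O)(=O)C(F)(F)F)[C@@]2(C)CCCC(C)(C)[C@H]12 | intermediate
19 | furan-3-carbaldehyde | O=Cc1ccoc1 | starting material
20 | 3-vinylfuran | C=Cc1ccoc1 | intermediate
21 | B-[2-(furan-3-yl)ethyl]-9-borabicyclo[3.3.1]nonane | c1occc1CCB1C2CCCC1CCC2 | intermediate
22 | 6β-(triethylsilyloxy)-15,16-epoxylabda-8,13(16),14-triene | CC[Si](CC)(CC)O[C@@H]1CC(C)=C(CCc3ccoc3)[C@@]2(C)CCCC(C)(C)[C@H]12 | intermediate
23 | 15,16-endoperoxide of 22 (2,3,7-trioxabicyclo[2.2.1]hept-5-ene; bridgehead epimers) | CC[Si](CC)(CC)O[C@@H]1CC(C)=C(CCC3=CC4OOC3O4)[C@@]2(C)CCCC(C)(C)[C@H]12 | intermediate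
24 | 16-hydroxy-6β-(triethylsilyloxy)labda-8,13-dien-15,16-olide (C16 epimers) | CC[Si](CC)(CC)O[C@@H]1CC(C)=C(CCC3=CC(=O)OC3O)[C@@]2(C)CCCC(C)(C)[C@H]12 | intermediate
25 | sodium (13Z)-16-hydroxy-6β-(triethylsilyloxy)labda-8,13-dien-15-oate | CC[Si](CC)(CC)O[C@@H]1CC(C)=C(CC/C(CO)=C/C(=O)[O-])[C@@]2(C)CCCC(C)(C)[C@H]12.[Na+] | intermediate
26 | 6β-(triethylsilyloxy)labda-8,13-dien-15,16-olide | CC[Si](CC)(CC)O[C@@H]1CC(C)=C(CCC3=CC(=O)OC3)[C@@]2(C)CCCC(C)(C)[C@H]12 | intermediate
27 | 6β-hydroxylabda-8,13-dien-15,16-olide | O[C@@H]1CC(C)=C(CCC3=CC(=O)OC3)[C@@]2(C)CCCC(C)(C)[C@H]12 | intermediate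
28 | 6β-acetoxylabda-8,13-dien-15,16-olide (5S,6R,10S) | CC(=O)O[C@@H]1CC(C)=C(CCC2=CC(=O)OC2)[C@@]2(C)CCCC(C)(C)[C@H]12 | target

## Step count and least certain steps

Total step count: 17. Longest linear sequence: 16 steps from 1 (steps 1 to 11 and 13 to 17); step 12 is a one-step branch.

**Step 4 (key step).** The acryloyl group is the most reactive π-system in 8 toward hydride and radicals. It may be reduced by hydrogen-atom transfer or conjugate hydride addition before the isopropenyl radical forms, or the vinyl ketone may oligomerise. Fallback, from 8 back to 9: HBr in AcOH at 0 °C adds across the isopropenyl group, as it does with carvone, and also to the vinyl ketone, giving the bis-hydrobromide F1. Et3N regenerates the vinyl ketone by elimination of the β-bromo ketone and leaves the tertiary bromide F2. Slow addition of Bu3SnH with AIBN abstracts the bromine, produces the same C4 radical without any metal hydride, and closes ring A by the same 6-endo Giese cyclisation to 9.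

**Step 7.** The secondary C1 radical sits next to the carbon that bears the C9 carbonyl and may undergo a 1,2-acyl shift (Dowd–Beckwith type) before hydrogen transfer. The β-hydroxy ketone may also suffer retro-aldol cleavage during step 6. Fallback, from 9 back to 12, without a C1 radical or a C1 alcohol: kinetic enolisation of the saturated ketone with KN(SiMe3)2 and trapping with PhNTf2 gives the C1 enol triflate F3. Reduction with Pd(OAc)2, PPh3 and tributylammonium formate gives the Δ1-alkene F4. Hydrogenation with RhCl(PPh3)3 saturates the disubstituted C1=C2 alkene in preference to the trisubstituted enone and gives 12.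

**Step 8.** Hydrogen abstraction at the neopentyl-type C6 methylene may be slow. Abstraction at the C17 methyl group and nucleophilic epoxidation of the enone by tert-butyl peroxide anion would then compete. Fallback, from 12 back to 14: Et3N and t-BuMe2SiOTf give the silyl dienol ether F5. Rubottom-type oxidation with dimethyldioxirane and an acidic work-up gives the γ-hydroxy enone F6 (probably mainly the 6α epimer, which does not matter). Dess–Martin oxidation gives 14.

**Step 13.** Oxidative addition and transmetalation at the tetrasubstituted triflate beside quaternary C10 may be slow. Triflate hydrolysis and decomposition of the alkylborane would then take over. Fallback, from 18 back to 22, moving the sp3 coupling to an unhindered site: Stille coupling of 18 with tributyl(vinyl)stannane (Pd(PPh3)4, LiCl) gives the 9-vinyl diene F7. 9-BBN-H adds to the terminal vinyl carbon only and gives the borane F8. Suzuki–Miyaura coupling of F8 with 3-bromofuran (PdCl2(dppf), K3PO4) gives 22.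

**Step 14.** Singlet oxygen may undergo an ene reaction with the electron-rich tetrasubstituted C8=C9 alkene in competition with addition to the furan, which would consume material as allylic hydroperoxides. Fallback, from 18 to 26, with the butenolide made before it meets the alkene: commercial 2-(furan-3-yl)ethanol F9 is photo-oxygenated as in step 14 to the hydroxybutenolide F10 and reduced as in step 15 to 4-(2-hydroxyethyl)furan-2(5H)-one F11. Appel iodination (I2, PPh3, imidazole) gives the iodide F12, and zinc insertion (Zn, LiCl) gives the alkylzinc iodide F13. Negishi coupling of F13 with 18 (Pd(OAc)2, 2-dicyclohexylphosphino-2',6'-dimethoxybiphenyl) gives 26 directly.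

## Further compounds

F1 | step 4 | 6-(3-bromopropanoyl)-5-(2-bromopropan-2-yl)-2,6-dimethylcyclohex-2-enone (configuration as in 8) | BrCCC(=O)[C@@]1(C)[C@H](C(C)(C)Br)CC=C(C)C1=O
F2 | step 4 | 6-acryloyl-5-(2-bromopropan-2-yl)-2,6-dimethylcyclohex-2-enone (configuration as in 8) | C=CC(=O)[C@@]1(C)[C@H](C(C)(C)Br)CC=C(C)C1=O
F3 | step 7 | 4,4,8,10-tetramethyl-9-oxo-trans-decala-1,7-dien-1-yl triflate | C1C=C(C)C(=O)[C@@]2(C)C(OS(=O)(=O)C(F)(F)F)=CCC(C)(C)[C@H]12
F4 | step 7 | 4,4,8,10-tetramethyl-trans-decala-1,7-dien-9-one | C1C=C(C)C(=O)[C@@]2(C)C=CCC(C)(C)[C@H]12
F5 | step 8 | 9-(tert-butyldimethylsilyloxy)-4,4,8,10-tetramethyl-trans-decala-6,8-diene | C1=CC(C)=C(O[Si](C)(C)C(C)(C)C)[C@@]2(C)CCCC(C)(C)[C@H]12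
F6 | step 8 | 6α-hydroxy-4,4,8,10-tetramethyl-trans-decal-7-en-9-one (6β epimer also acceptable) | O[C@H]1C=C(C)C(=O)[C@@]2(C)CCCC(C)(C)[C@H]12
F7 | step 13 | 6β-(triethylsilyloxy)-9-vinyl-4,4,8,10-tetramethyl-trans-decal-8-ene | CC[Si](CC)(CC)O[C@@H]1CC(C)=C(C=C)[C@@]2(C)CCCC(C)(C)[C@H]12
F8 | step 13 | B-alkyl-9-borabicyclo[3.3.1]nonane from F7 (boron on C12) | CC[Si](CC)(CC)O[C@@H]1CC(C)=C(CCB3C4CCCC3CCC4)[C@@]2(C)CCCC(C)(C)[C@H]12
F9 | step 14 | 2-(furan-3-yl)ethanol | OCCc1ccoc1
F10 | step 14 | 5-hydroxy-4-(2-hydroxyethyl)furan-2(5H)-one | OCCC1=CC(=O)OC1O
F11 | step 14 | 4-(2-hydroxyethyl)furan-2(5H)-one | OCCC1=CC(=O)OC1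
F12 | step 14 | 4-(2-iodoethyl)furan-2(5H)-one | ICCC1=CC(=O)OC1
F13 | step 14 | [2-(5-oxo-2,5-dihydrofuran-3-yl)ethyl]zinc iodide | I[Zn]CCC1=CC(=O)OC1
A1 | alternative 1 | 6β-(tert-butyldimethylsilyloxy)-9-(trimethylsilyl)-17-nor-trans-decal-8-en-8-yl triflate (cyclohexyne precursor) | CC(C)(C)[Si](C)(C)O[C@@H]1CC(OS(=O)(=O)C(F)(F)F)=C([Si](C)(C)C)[C@@]2(C)CCCC(C)(C)[C@H]12
A2 | alternative 1 | 3-(2-iodoethyl)furan | ICCc1ccoc1
A3 | alternative 1 | 6β-(tert-butyldimethylsilyloxy)-15,16-epoxylabda-8,13(16),14-triene | CC(C)(C)[Si](C)(C)O[C@@H]1CC(C)=C(CCc2ccoc2)[C@@]2(C)CCCC(C)(C)[C@H]12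
A4 | alternative 2 | tert-butyldimethylsilyl dienol ether of 1-(2,6,6-trimethylcyclohex-1-enyl)ethanone | C=C(O[Si](C)(C)C(C)(C)C)C1=C(C)CCCC1(C)C
A5 | alternative 2 | 1-(but-2-ynoyl)-3,5-dimethylpyrazole | CC#CC(=O)n1nc(C)cc1C
A6 | alternative 2 | ring-B cyclohexadiene adduct (C6 silyl enol ether, C8=C9 alkene, C11 acyl pyrazole) | CC1=C(C(=O)n2nc(C)cc2C)[C@@]2(C)CCCC(C)(C)C2=C(O[Si](C)(C)C(C)(C)C)C1
A7 | alternative 3 | (E)-4-(3-hydroxy-6-methoxy-2,4-dimethylphenyl)-4-methylpent-2-enyl methyl carbonate | COc1cc(C)c(O)c(C)c1C(C)(C)/C=C/COC(=O)OC
A8 | alternative 3 | bicyclic 6-methoxy-cyclohexa-5,7-dien-9-one with quaternary C10 | COC1=C2C(C)(C)C=CC[C@]2(C)C(=O)C(C)=C1
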